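## Structural features

The target is a labdane-type diterpenoid of the antipodal series. A trans-fused decalin (ring A, C1–C5 and C10; ring B, C5–C10) is joined through the chain C11–C12 to C13 of a β-hydroxy-γ-butyrolactone (C13–C16, ring oxygen between C15 and C16). Ring B is a fully substituted cyclohexenone (C7 ketone, C8=C9, methyl C17 on C8, chain on C9) with a secondary alcohol at C6, α to the ketone. The contiguous stereocentres are the quaternary C10, C5 and C6: the C10 methyl and the C6 hydroxyl share one face (the hydroxyl is axial, 1,3-diaxial to the C10 methyl and one C4 methyl), and H5 and H6 lie on the other. The fourth stereocentre, the tertiary carbinol C13, is four bonds from ring B and cannot be controlled from it. The fragile groups are the α-ketol (base moves the axial C6 alcohol to the more stable equatorial position through the enediol, and air then oxidises it to the diosphenol) and the β-hydroxy lactone (ring opening, dehydration). The real difficulty is the absolute configuration of the all-carbon quaternary C10, which has no heteroatom handle, and its relation to the remote C13. The key step exploits the position of C10 in ring B between C9 and C5: it is C4 of a cyclohexa-2,5-dienone whose enone arms C9=C8 and C5=C6 meet at the C7 carbonyl and are enantiotopic. Placing the side chain on C9 of one arm and a methyl group on C8 fixes C10, and the untouched arm C5=C6 stays as the acceptor for closing ring A.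

## Logic of the disconnections

33 to 30: the acyl–oxygen bond C15–O(C16) is cut and C15 is lowered to a primary alcohol, with the C13 and C16 oxygens tied in an acetonide. The free hydroxy lactone would not survive organomagnesium, enolate or hydride chemistry. The gain is an inert side chain whose two primary oxygens are told apart by protecting groups. The forward demand is an oxidation that takes only the primary C15 alcohol to the acid, and an acid release that leaves the α-ketol alone.

30 to 25 (through 29 and 28): the bonds C5–H and C6–H are cut, and C7 passes through the alcohol level. Any closure of ring A onto a planar ring B gives a cis fusion, and C5 can be inverted only while C6 is a carbonyl or enol carbon. The axial C6 alcohol requires hydride delivery to a C6 ketone from the face opposite the axial methyl groups, so C7 must not be a ketone at that moment. Both stereocentres vanish in 25. The forward demands are: hydride at C7 first, ketonisation of the enol to the trans fusion, a second hydride anti to the methyl groups, and re-oxidation of the allylic C7 alcohol only.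

25 to 21: the C6–O bond is cut. C6 is the only α′-methylene of the enone, so the oxygen can be introduced by enolate hydroxylation and oxidation. The gain is a ring B with a single oxygen. The demand is kinetic deprotonation at C6 and not at the γ-position C11.

21 to 20: the C4–C5 bond is cut, opening ring A to the 4-methylpent-3-enyl chain on C10 and an enone arm. A tertiary radical at C4, made by hydrogen-atom transfer to the trisubstituted alkene, is the natural partner for the β-carbon C5. The gain is a monocyclic precursor. The demand is attack at C5 and not at the fully substituted C9; the cis fusion is accepted.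

20 to 19: the C8=C9 double bond is removed. The saturated C8/C9 pattern is what conjugate addition and enolate alkylation deliver, and restoring the alkene later erases both centres. The demand is a dehydrogenation that can only run into C8–C9, which holds because the other α-carbon is already vinylic.

19 to 6 and 17: the bonds C9–C11 and C8–C17 are cut. This is the convergent step: an achiral dienone meets a chiral-pool side chain and an electrophilic methyl source. All stereochemical demand at C10 is concentrated in the choice of one enone arm by a chiral copper catalyst; the step also needs 1,4- over 1,2-addition and C-methylation of the enolate.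

6 to 1 and 2 (through 5): one ring C=C is returned to a C–C bond, then the Michael bond from C10 to the adjacent ring CH2 and the aldol C=C bond of the other arm are cut. This gives an α-branched aldehyde and a vinyl ketone. The demand is buffered hydrolysis and cyclisation that spare the trisubstituted alkene.

17 to 7 (through 16, 15, 13, 12, 11, 10 and 8): the C11–Mg bond, one carbon beyond C11 (ozonolysis) and the C12–C13 bond are cut. C12–C13 is formed by allylation at the carbinol carbon of malic acid, temporarily held in a dioxolanone that preserves its stereochemical information. The gain is that C13 comes from the chiral pool with retention. The demand is alkylation anti to the tert-butyl group and a regioselective acetonide.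

## Other disconnections considered

Alternative 1: The cut runs through C1–C10 and C4–C5. Ring A is removed, ring B becomes the quinone A1 (2-methoxy-3,5-dimethyl-1,4-benzoquinone) and the partner is the diene A2 (4-methylpenta-1,3-diene). Forward, a cationic chiral oxazaborolidinium Lewis acid (oxazaborolidine protonated by HNTf2) would bind the C6 carbonyl of A1 and guide A2 onto C10=C5 in an endo Diels–Alder reaction. The product would be the cis-fused adduct A3 with C10 as required.
- In its favour: one catalytic step would create ring A, the quaternary C10 and the gem-dimethyl C4 from two small achiral partners. C6 arrives as a ketone beside C5, so the cis-to-trans correction needs only enolisation. The C7-methoxy/C9-carbonyl pair is a vinylogous ester, so addition of the C11–C16 organometallic at C9 and acidic transposition (Stork–Danheiser) would give the C7-keto-C8=C9 enone with the chain attached. On these three points (ring and quaternary centre in one step, easy C5 epimerisation, fewer steps on paper) the alternative is the better plan.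
- Against it: A2 carries a cis-methyl group on the terminus that must bond to C5. This destabilises the s-cis conformer and makes such dienes sluggish and prone to cationic oligomerisation under strong Lewis acids. The regiochemistry needs catalyst binding at C6=O and not at the more basic vinylogous-ester carbonyl C9=O. After A3 the route still needs selective hydrogenation of C2=C3, differentiation of the C6 and C9 carbonyls, and addition of a valuable chiral nucleophile to a neopentyl carbonyl next to C10.
- Comparison: both plans let a chiral catalyst control C10. The chosen plan does so on an intrinsically reactive acceptor and attaches the side chain in the same step instead of late at a hindered ketone. In handling C13 the two are equal, since both import it from the same building block.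

Alternative 2: The cut is the C16–O bond of the lactone. The hydroxy lactone is traced to the 3-silyloxycyclobutanone A4, in which C15 is the ketone and C14 and C16 are its diastereotopic α-methylene groups. Forward, Sc(OTf)3 with a chiral N,N′-dioxide ligand and H2O2 would form the Criegee intermediate and let one methylene migrate to oxygen. This expands the ring to the γ-lactone and sets C13 in A5, the bis-silyl ether of the target.
- In its favour: ring strain makes the cyclobutanone far more reactive than the C7 enone carbonyl. The lactone is written directly in its final oxidation state, whereas the chosen plan must deprotect, oxidise and lactonise at the end; here the alternative is better in step economy. Before this step the side chain has no stereocentre, so the organometallic used to attach it would be simpler.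
- Against it: C13 is remote from the decalin, so the substrate gives no help. The catalyst alone must distinguish two methylene groups whose surroundings differ only through OSiR3 and CH2CH2R on a fully substituted carbon. That pattern is less secure than the 3-monosubstituted or 3-aryl cyclobutanones on which this catalysis rests. A shortfall would give the C13 epimer, which would be hard to separate. The step also does nothing for C10, C5 and C6.
- Comparison: the chosen plan takes C13 from L-malic acid with certainty, at the price of several functional-group operations. The two are equal in convergence.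

Alternative 3: The cut is C9–C10. Ring B opens to the (Z)-configured tetrasubstituted vinyl iodide A6, whose chain C9–C8–C7–C6 hangs from C5 of a 2,6,6-trimethylcyclohex-2-enyl ring A. Forward, zerovalent palladium (from Pd(OAc)2 and PPh3, with Ag2CO3 as halide scavenger) would insert into C9–I. The vinylpalladium would add across C10=C1 in a 6-exo carbopalladation that makes the quaternary C10. β-Hydride elimination, possible only toward C2, would leave C1=C2 in the cis-fused diene A7.
- In its favour: intramolecular Heck reactions are dependable for congested quaternary centres. The C10 configuration is relayed through the tether from the existing C5 centre and is not a choice between two similar substituents; on this point the alternative is better than the arm selection of the chosen plan. Ring A with its gem-dimethyl group is bought, not built, and the side chain and both ring-B oxygens are in place before the ring closes.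
- Against it: A6 needs an enantioenriched C5 centre, a stereodefined tetrasubstituted vinyl iodide and a protected C6/C7 diol, which is a long linear preparation. The fusion comes out cis, so C5 must be inverted through a C6 carbonyl exactly as in the chosen plan (equal), but here only after unmasking and oxidising the C6 alcohol. C1=C2 must then be hydrogenated in the presence of C8=C9, and a stoichiometric silver salt is consumed.
- Comparison: the alternative matches the chosen plan in convergence, is stronger in the certainty of the C10-forming event, and is weaker in the length and difficulty of the route to its precursor.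

Key step: step 11

Remark: positions carry labdane numbers (C1–C20) in all intermediates. Aldehyde 1 is used as the racemate because its stereocentre becomes the prochiral C10 of 6.

Remark: replacing H at C2 of L-malic acid with retention gives C13 as in the target, and the arm selection leading to (4R)-19 gives C10 as in the target. The SMILES of 17 and 19 encode exactly this, so no structural correction is needed.

Remark: SC denotes the protected side chain 2-[(4S)-4-(2-{[tert-butyl(dimethyl)silyl]oxy}ethyl)-2,2-dimethyl-1,3-dioxolan-4-yl]ethyl (C11–C16).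

## Route

Step 1
Reactants: 1 2,6-dimethylhept-5-enal (racemic); 2 but-3-en-2-one (methyl vinyl ketone)
Product: 5 4-methyl-4-(4-methylpent-3-en-1-yl)cyclohex-2-en-1-one (racemic), via pyrrolidine enamine 3 (not isolated), via keto aldehyde 4 (not isolated)
Conditions: pyrrolidine, PhMe, reflux (Dean–Stark); 2, rt → 60 °C; then AcOH/NaOAc/H2O, reflux
Reagents that add atoms: none
Why: Stork enamine Michael addition of the α-branched aldehyde to the vinyl ketone followed by hydrolysis and intramolecular aldol condensation (Robinson annulation) is the standard entry to 4,4-disubstituted cyclohexenones; the acetate buffer spares the trisubstituted alkene.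

Step 2
Reactants: 5 4-methyl-4-(4-methylpent-3-en-1-yl)cyclohex-2-en-1-one
Product: 6 4-methyl-4-(4-methylpent-3-en-1-yl)cyclohexa-2,5-dien-1-one
Conditions: IBX (2.5 equiv), DMSO, 80 °C
Reagents that add atoms: none
Why: IBX dehydrogenation of the saturated α,β-positions of an enone gives the cross-conjugated dienone; C4 is quaternary, so no phenol can form, and the isolated alkene is inert to the reagent.

Step 3
Reactants: 7 L-malic acid
Product: 8 [(2S,4S)-2-tert-butyl-5-oxo-1,3-dioxolan-4-yl]acetic acid (cis)
Conditions: t-BuCHO, TsOH (cat.), H2SO4 (cat.), pentane, reflux (Dean–Stark)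
Reagents that add atoms: 2,2-dimethylpropanal (pivalaldehyde), CC(C)(C)C=O
Why: Acetalisation of the α-hydroxy acid unit gives the five-membered dioxolanone, with the tert-butyl group cis to the CH2CO2H arm under thermodynamic control; the new acetal centre stores the chirality for the next step (self-regeneration of stereocentres).

Step 4
Reactants: 8 [(2S,4S)-2-tert-butyl-5-oxo-1,3-dioxolan-4-yl]acetic acid
Product: 10 [(2S,4S)-2-tert-butyl-5-oxo-4-(prop-2-en-1-yl)-1,3-dioxolan-4-yl]acetic acid, via dilithium enolate 9 (not isolated)
Conditions: LiN(SiMe3)2 (2.2 equiv), THF, −78 °C; allyl bromide, −78 → −20 °C; aq. HCl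
Reagents that add atoms: 3-bromoprop-1-ene (allyl bromide), C=CCBr
Why: Enolate alkylation of the dioxolanone: the allyl group enters anti to the tert-butyl group, so it takes the place of the former H with overall retention at the malic carbinol carbon (future C13); the carboxylate is only a spectator.

Step 5
Reactants: 10 [(2S,4S)-2-tert-butyl-5-oxo-4-(prop-2-en-1-yl)-1,3-dioxolan-4-yl]acetic acid
Product: 11 (3S)-3-(hydroxymethyl)hex-5-ene-1,3-diol
Conditions: LiAlH4, THF, 0 °C → reflux; Fieser work-up
Reagents that add atoms: none
Why: Hydride reduction takes the acylal carbonyl (C16) and the acid (C15) to primary alcohols and releases the auxiliary aldehyde as its alcohol; the quaternary centre is untouched.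

Step 6
Reactants: 11 (3S)-3-(hydroxymethyl)hex-5-ene-1,3-diol
Product: 12 2-[(4S)-2,2-dimethyl-4-(prop-2-en-1-yl)-1,3-dioxolan-4-yl]ethan-1-ol
Conditions: Me2C(OMe)2, TsOH (cat.), acetone, rt
Reagents that add atoms: 2,2-dimethoxypropane, COC(C)(C)OC
Why: Thermodynamic acetonide formation selects the five-membered ring across the C13 and C16 oxygens; the six-membered alternative across C13-O/C15-O would force a C13 substituent into a 1,3-diaxial clash with an acetal methyl group.

Step 7
Reactants: 12 2-[(4S)-2,2-dimethyl-4-(prop-2-en-1-yl)-1,3-dioxolan-4-yl]ethan-1-ol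
Product: 13 tert-butyl{2-[(4S)-2,2-dimethyl-4-(prop-2-en-1-yl)-1,3-dioxolan-4-yl]ethoxy}dimethylsilane
Conditions: TBSCl, imidazole, CH2Cl2, 0 °C → rt
Reagents that add atoms: tert-butyl(chloro)dimethylsilane, CC(C)(C)[Si](C)(C)Cl
Why: Standard silylation of the remaining primary alcohol (C15-OH) gives an ether that tolerates ozone, organomagnesium and hydride reagents.

Step 8
Reactants: 13 tert-butyl{2-[(4S)-2,2-dimethyl-4-(prop-2-en-1-yl)-1,3-dioxolan-4-yl]ethoxy}dimethylsilane
Product: 15 2-[(4S)-4-(2-{[tert-butyl(dimethyl)silyl]oxy}ethyl)-2,2-dimethyl-1,3-dioxolan-4-yl]ethan-1-ol, via ozonide 14 (not isolated)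
Conditions: O3, CH2Cl2, −78 °C; then NaBH4, MeOH, −78 → 0 °C
Reagents that add atoms: ozone, [O-][O+]=O
Why: Ozonolysis with reductive work-up trims the allyl group by one carbon and leaves the two-carbon arm C12–C11 as a primary alcohol; silyl ether and acetonide are stable to both reagents.

Step 9
Reactants: 15 2-[(4S)-4-(2-{[tert-butyl(dimethyl)silyl]oxy}ethyl)-2,2-dimethyl-1,3-dioxolan-4-yl]ethan-1-ol
Product: 16 {2-[(4R)-4-(2-bromoethyl)-2,2-dimethyl-1,3-dioxolan-4-yl]ethoxy}(tert-butyl)dimethylsilane
Conditions: CBr4, PPh3, imidazole, CH2Cl2, 0 °C
Reagents that add atoms: tetrabromomethane, BrC(Br)(Br)Br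
Why: The Appel reaction converts the primary alcohol to the bromide under buffered, nearly neutral conditions that keep the acetonide; the descriptor changes to R only through the priority change.

Step 10
Reactants: 16 {2-[(4R)-4-(2-bromoethyl)-2,2-dimethyl-1,3-dioxolan-4-yl]ethoxy}(tert-butyl)dimethylsilane
Product: 17 (2-{(4R)-4-[2-(tert-butyldimethylsilyloxy)ethyl]-2,2-dimethyl-1,3-dioxolan-4-yl}ethyl)magnesium bromide (solution in Et2O)
Conditions: Mg turnings (activated with BrCH2CH2Br, cat.), Et2O, reflux → rt; titrate
Reagents that add atoms: magnesium, [Mg]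
Why: Oxidative insertion of magnesium into the primary C–Br bond; the oxygen is γ to the metal, so β-elimination is not possible, and diethyl ether is the solvent in which the following copper catalysis is most selective.

Step 11
Reactants: 6 4-methyl-4-(4-methylpent-3-en-1-yl)cyclohexa-2,5-dien-1-one (1.5 equiv); 17 side-chain Grignard reagent (limiting)
Product: 19 (4R,5R,6R)-5-SC-4,6-dimethyl-4-(4-methylpent-3-en-1-yl)cyclohex-2-en-1-one, via magnesium enolate 18 (not isolated)
Conditions: CuBr·SMe2 (5 mol %), (R)-1-[(SP)-2-(diphenylphosphino)ferrocenyl]ethyldicyclohexylphosphine or its mirror image (6 mol %), t-BuOMe, −78 °C, 17 added over 2 h; then CH3I (10 equiv), DMPU, −78 → 0 °C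
Reagents that add atoms: iodomethane, CI
Why: Transmetalation of 17 to the chiral diphosphine–copper bromide complex gives an alkylcopper species that binds one C=C of 6 as a π-complex, adds at the β-carbon C9 and, after reductive elimination from the trivalent copper intermediate, leaves the C9–C11 bond and magnesium enolate 18; this is the copper-catalysed asymmetric conjugate addition of Grignard reagents to cyclic enones, used as a desymmetrisation of a 4,4-disubstituted cyclohexa-2,5-dienone with alkylation of the enolate. No ring is closed. C10 is fixed solely by which enantiotopic arm is attacked: the ligand chooses the enantioface of the C=C it accepts, and the preference for passing the methyl group and not the longer chain at C10 decides on which arm that face is used, so the ligand antipode is matched to this substrate bias to give the (4R) product. C9 is set in the same event (chain cis to the C10 methyl) and C8 by C-methylation of 18 anti to the new C9 substituent; both centres disappear in step 12, so only the arm selection has to be high. 1,4- over 1,2-addition is secured by slow addition of 17 to the catalyst-loaded dienone at −78 °C in a weakly coordinating ether, and a second addition is excluded because the product stays as enolate 18 until the quench. DMPU raises the reactivity of the magnesium enolate toward CH3I so that carbon and not oxygen is methylated, and the cheap dienone is used in excess so that 17 is fully consumed.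

Step 12
Reactants: 19 (4R,5R,6R)-5-SC-4,6-dimethyl-4-(4-methylpent-3-en-1-yl)cyclohex-2-en-1-one
Product: 20 (4R)-3-SC-2,4-dimethyl-4-(4-methylpent-3-en-1-yl)cyclohexa-2,5-dien-1-one
Conditions: IBX (3 equiv), DMSO, 75 °C
Reagents that add atoms: none
Why: IBX dehydrogenation through the only available enol (toward C8) installs C8=C9 and removes the C8 and C9 stereocentres; the other α-carbon is already vinylic, so the regiochemistry is unambiguous.

Step 13
Reactants: 20 (4R)-3-SC-2,4-dimethyl-4-(4-methylpent-3-en-1-yl)cyclohexa-2,5-dien-1-one
Product: 21 (4aR,8aS)-4-SC-3,4a,8,8-tetramethyl-4a,5,6,7,8,8a-hexahydronaphthalen-2(1H)-one (cis-fused)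
Conditions: Fe(acac)3 (30 mol %), PhSiH3 (2.5 equiv), EtOH/(CH2OH)2 5:1, 60 °C, 0.02 M
Reagents that add atoms: none
Why: Hydrogen-atom transfer from an iron hydride to C3 of the trisubstituted alkene gives the tertiary C4 radical, which adds 6-exo-trig to C5 of the less substituted enone arm (C9 is fully substituted); reduction and protonation of the α-keto radical complete a reductive olefin coupling of the Giese type. The chain reaches C5 from the face of C10 that carries C1, so the fusion is necessarily cis (H5 syn to the C10 methyl), which is corrected in step 16.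

Step 14
Reactants: 21 (4aR,8aS)-4-SC-3,4a,8,8-tetramethyl-4a,5,6,7,8,8a-hexahydronaphthalen-2(1H)-one
Product: 23 (4aR,8aS)-1-hydroxy-4-SC-3,4a,8,8-tetramethyl-4a,5,6,7,8,8a-hexahydronaphthalen-2(1H)-one (cis-fused; C6 epimers), via potassium enolate 22 (not isolated)
Conditions: KN(SiMe3)2, THF, −78 °C; 2-(phenylsulfonyl)-3-phenyloxaziridine, −78 °C; aq. NH4Cl
Reagents that add atoms: 2-(phenylsulfonyl)-3-phenyloxaziridine, O=S(=O)(c1ccccc1)N1OC1c1ccccc1
Why: Kinetic deprotonation of the enone at the α′-methylene C6 (cross-conjugated enolate) and electrophilic hydroxylation with the N-sulfonyloxaziridine is the standard α′-hydroxylation of enones; the C6 configuration does not matter because it is erased in the next step.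

Step 15
Reactants: 23 (4aR,8aS)-1-hydroxy-4-SC-3,4a,8,8-tetramethyl-4a,5,6,7,8,8a-hexahydronaphthalen-2(1H)-one
Product: 25 (4aS)-1-hydroxy-4-SC-3,4a,8,8-tetramethyl-5,6,7,8-tetrahydronaphthalen-2(4aH)-one (diosphenol), via cis-fused 6,7-dione 24 (not isolated)
Conditions: Dess–Martin periodinane, NaHCO3, CH2Cl2, rt; then Et3N, rt
Reagents that add atoms: none
Why: Dess–Martin oxidation of the α-ketol gives the 1,2-dione, which enolises toward C5 under mild base to the conjugated diosphenol, the stable tautomer of ring-fusion 6,7-diones; this makes C5 and C6 planar (the 4a descriptor changes only through priorities).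

Step 16
Reactants: 25 (4aS)-1-hydroxy-4-SC-3,4a,8,8-tetramethyl-5,6,7,8-tetrahydronaphthalen-2(4aH)-one
Product: 28 (1R,4aR,8aR)-4-SC-3,4a,8,8-tetramethyl-1,2,4a,5,6,7,8,8a-octahydronaphthalene-1,2-diol (trans-fused; C7 epimers), via enol 26 (not isolated), via trans-fused 7-hydroxy-6-ketone 27 (not isolated)
Conditions: CeCl3·7H2O, NaBH4 (excess, in portions), MeOH, −40 → 0 °C
Reagents that add atoms: none
Why: Luche reduction: the trivalent cerium salt directs hydride 1,2 to the C7 carbonyl, the only reducible carbon while C6 is an enol carbon. The resulting enol 26 ketonises by protonation of C5 on the face opposite the C10 methyl group, which gives the trans fusion (also the thermodynamic one). The C6 ketone of 27 is then reduced from the face opposite the axial methyl groups on C10 and C4, placing the C6 hydroxyl axial as in the target; the C7 configuration is irrelevant.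

Step 17
Reactants: 28 (1R,4aR,8aR)-4-SC-3,4a,8,8-tetramethyl-1,2,4a,5,6,7,8,8a-octahydronaphthalene-1,2-diol
Product: 29 (1R,4aR,8aR)-1-hydroxy-4-SC-3,4a,8,8-tetramethyl-4a,5,6,7,8,8a-hexahydronaphthalen-2(1H)-one
Conditions: MnO2 (activated, excess), CH2Cl2, rt
Reagents that add atoms: none
Why: MnO2 oxidises allylic alcohols selectively, so the C7 alcohol returns to the enone carbonyl while the saturated, hindered axial C6 alcohol stays; neutral conditions avoid enediol equilibration at C6.

Step 18
Reactants: 29 (1R,4aR,8aR)-1-hydroxy-4-SC-3,4a,8,8-tetramethyl-4a,5,6,7,8,8a-hexahydronaphthalen-2(1H)-one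
Product: 30 (1R,4aR,8aR)-1-hydroxy-4-{2-[(4S)-4-(2-hydroxyethyl)-2,2-dimethyl-1,3-dioxolan-4-yl]ethyl}-3,4a,8,8-tetramethyl-4a,5,6,7,8,8a-hexahydronaphthalen-2(1H)-one
Conditions: HF·pyridine, pyridine, THF, 0 °C → rt
Reagents that add atoms: none
Why: Buffered fluoride cleaves the primary silyl ether and leaves the acetonide; the slightly acidic medium is chosen over basic fluoride so that the α-ketol is neither epimerised nor autoxidised.

Step 19
Reactants: 30 (1R,4aR,8aR)-1-hydroxy-4-{2-[(4S)-4-(2-hydroxyethyl)-2,2-dimethyl-1,3-dioxolan-4-yl]ethyl}-3,4a,8,8-tetramethyl-4a,5,6,7,8,8a-hexahydronaphthalen-2(1H)-one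
Product: 33 (1R,4aR,8aR)-1-hydroxy-4-{2-[(3S)-3-hydroxy-5-oxooxolan-3-yl]ethyl}-3,4a,8,8-tetramethyl-4a,5,6,7,8,8a-hexahydronaphthalen-2(1H)-one (CNP0324736.4), via acetonide acid 31 (not isolated), via trihydroxy acid 32 (not isolated)
Conditions: TEMPO (20 mol %), PhI(OAc)2 (2.5 equiv), MeCN/H2O, rt; Na2S2O3; then 1 M HCl, THF, rt
Reagents that add atoms: water, O
Why: The oxoammonium oxidation (TEMPO with PhI(OAc)2 in wet acetonitrile) takes the unhindered primary C15 alcohol through the aldehyde hydrate to the acid and is slow at the hindered secondary C6 alcohol. Dilute acid then hydrolyses the acetonide, and the γ-hydroxy acid closes spontaneously to the five-membered lactone through the C16 oxygen; the protecting groups decided beforehand which carbon is oxidised.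

## Compound list

1 | 2,6-dimethylhept-5-enal (racemic) | CC(C)=CCCC(C)C=O | starting material
2 | but-3-en-2-one (methyl vinyl ketone) | CC(=O)C=C | starting material
3 | 1-(2,6-dimethylhepta-1,5-dien-1-yl)pyrrolidine | CC(C)=CCCC(C)=CN1CCCC1 | intermediate (not isolated)
4 | 2,6-dimethyl-2-(3-oxobutyl)hept-5-enal (racemic) | CC(C)=CCCC(C)(CCC(C)=O)C=O | intermediate (not isolated)
5 | 4-methyl-4-(4-methylpent-3-en-1-yl)cyclohex-2-en-1-one (racemic) | CC(C)=CCCC1(C)CCC(=O)C=C1 | intermediate
6 | 4-methyl-4-(4-methylpent-3-en-1-yl)cyclohexa-2,5-dien-1-one | CC(C)=CCCC1(C)C=CC(=O)C=C1 | intermediate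
7 | L-malic acid, (S)-2-hydroxybutanedioic acid | O[C@@H](CC(=O)O)C(=O)O | starting material
8 | [(2S,4S)-2-tert-butyl-5-oxo-1,3-dioxolan-4-yl]acetic acid (cis) | CC(C)(C)[C@H]1O[C@@H](CC(=O)O)C(=O)O1 | intermediate
9 | dilithium enolate-carboxylate of 8 | [Li]OC1=C(CC(=O)O[Li])O[C@H](C(C)(C)C)O1 | intermediate (not isolated)
10 | [(2S,4S)-2-tert-butyl-5-oxo-4-(prop-2-en-1-yl)-1,3-dioxolan-4-yl]acetic acid | CC(C)(C)[C@H]1O[C@@](CC=C)(CC(=O)O)C(=O)O1 | intermediate
11 | (3S)-3-(hydroxymethyl)hex-5-ene-1,3-diol | C=CC[C@](O)(CCO)CO | intermediate
12 | 2-[(4S)-2,2-dimethyl-4-(prop-2-en-1-yl)-1,3-dioxolan-4-yl]ethan-1-ol | C=CC[C@]1(CCO)COC(C)(C)O1 | intermediate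
13 | tert-butyl{2-[(4S)-2,2-dimethyl-4-(prop-2-en-1-yl)-1,3-dioxolan-4-yl]ethoxy}dimethylsilane | C=CC[C@]1(CCO[Si](C)(C)C(C)(C)C)COC(C)(C)O1 | intermediate
14 | ozonide (1,2,4-trioxolane) of 13, trioxolane carbon unassigned | C1OC(C[C@]2(CCO[Si](C)(C)C(C)(C)C)COC(C)(C)O2)OO1 | intermediate (not isolated)
15 | 2-[(4S)-4-(2-{[tert-butyl(dimethyl)silyl]oxy}ethyl)-2,2-dimethyl-1,3-dioxolan-4-yl]ethan-1-ol | OCC[C@]1(CCO[Si](C)(C)C(C)(C)C)COC(C)(C)O1 | intermediate
16 | {2-[(4R)-4-(2-bromoethyl)-2,2-dimethyl-1,3-dioxolan-4-yl]ethoxy}(tert-butyl)dimethylsilane | BrCC[C@]1(CCO[Si](C)(C)C(C)(C)C)COC(C)(C)O1 | intermediate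
17 | (2-{(4R)-4-[2-(tert-butyldimethylsilyloxy)ethyl]-2,2-dimethyl-1,3-dioxolan-4-yl}ethyl)magnesium bromide | Br[Mg]CC[C@]1(CCO[Si](C)(C)C(C)(C)C)COC(C)(C)O1 | intermediate
18 | bromomagnesium dienolate from addition of 17 to C9 of 6 (O–C7=C8, C5=C6) | Br[Mg]OC1=C[C@@H](CC[C@]2(CCO[Si](C)(C)C(C)(C)C)COC(C)(C)O2)[C@](C)(CCC=C(C)C)C=C1 | intermediate (not isolated)
19 | (4R,5R,6R)-5-SC-4,6-dimethyl-4-(4-methylpent-3-en-1-yl)cyclohex-2-en-1-one | C[C@H]1C(=O)C=C[C@@](C)(CCC=C(C)C)[C@@H]1CC[C@]1(CCO[Si](C)(C)C(C)(C)C)COC(C)(C)O1 | intermediate
20 | (4R)-3-SC-2,4-dimethyl-4-(4-methylpent-3-en-1-yl)cyclohexa-2,5-dien-1-one | CC1=C(CC[C@]2(CCO[Si](C)(C)C(C)(C)C)COC(C)(C)O2)[C@](C)(CCC=C(C)C)C=CC1=O | intermediate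
21 | (4aR,8aS)-4-SC-3,4a,8,8-tetramethyl-4a,5,6,7,8,8a-hexahydronaphthalen-2(1H)-one (cis-fused) | CC1=C(CC[C@]2(CCO[Si](C)(C)C(C)(C)C)COC(C)(C)O2)[C@]2(C)CCCC(C)(C)[C@@H]2CC1=O | intermediate
22 | potassium enolate of 21 (O–C7=C6) | CC1=C(CC[C@]2(CCO[Si](C)(C)C(C)(C)C)COC(C)(C)O2)[C@]2(C)CCCC(C)(C)[C@@H]2C=C1O[K] | intermediate (not isolated)
23 | (4aR,8aS)-1-hydroxy-4-SC-3,4a,8,8-tetramethyl-4a,5,6,7,8,8a-hexahydronaphthalen-2(1H)-one (cis-fused, C6 epimers) | CC1=C(CC[C@]2(CCO[Si](C)(C)C(C)(C)C)COC(C)(C)O2)[C@]2(C)CCCC(C)(C)[C@@H]2C(O)C1=O | intermediate
24 | (4aR,8aS)-4-SC-3,4a,8,8-tetramethyl-4a,5,6,7,8,8a-hexahydronaphthalene-1,2-dione (cis-fused) | CC1=C(CC[C@]2(CCO[Si](C)(C)C(C)(C)C)COC(C)(C)O2)[C@]2(C)CCCC(C)(C)[C@@H]2C(=O)C1=O | intermediate (not isolated)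
25 | (4aS)-1-hydroxy-4-SC-3,4a,8,8-tetramethyl-5,6,7,8-tetrahydronaphthalen-2(4aH)-one (diosphenol) | CC1=C(CC[C@]2(CCO[Si](C)(C)C(C)(C)C)COC(C)(C)O2)[C@]2(C)CCCC(C)(C)C2=C(O)C1=O | intermediate
26 | (4aS)-4-SC-3,4a,8,8-tetramethyl-2,4a,5,6,7,8-hexahydronaphthalene-1,2-diol (enol, C7 epimers) | CC1=C(CC[C@]2(CCO[Si](C)(C)C(C)(C)C)COC(C)(C)O2)[C@]2(C)CCCC(C)(C)C2=C(O)C1O | intermediate (not isolated)
27 | (4aR,8aR)-2-hydroxy-4-SC-3,4a,8,8-tetramethyl-4a,5,6,7,8,8a-hexahydronaphthalen-1(2H)-one (trans-fused, C7 epimers) | CC1=C(CC[C@]2(CCO[Si](C)(C)C(C)(C)C)COC(C)(C)O2)[C@]2(C)CCCC(C)(C)[C@H]2C(=O)C1O | intermediate (not isolated)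
28 | (1R,4aR,8aR)-4-SC-3,4a,8,8-tetramethyl-1,2,4a,5,6,7,8,8a-octahydronaphthalene-1,2-diol (trans-fused, C7 epimers) | CC1=C(CC[C@]2(CCO[Si](C)(C)C(C)(C)C)COC(C)(C)O2)[C@]2(C)CCCC(C)(C)[C@H]2[C@@H](O)C1O | intermediate
29 | (1R,4aR,8aR)-1-hydroxy-4-SC-3,4a,8,8-tetramethyl-4a,5,6,7,8,8a-hexahydronaphthalen-2(1H)-one | CC1=C(CC[C@]2(CCO[Si](C)(C)C(C)(C)C)COC(C)(C)O2)[C@]2(C)CCCC(C)(C)[C@H]2[C@@H](O)C1=O | intermediate
30 | (1R,4aR,8aR)-1-hydroxy-4-{2-[(4S)-4-(2-hydroxyethyl)-2,2-dimethyl-1,3-dioxolan-4-yl]ethyl}-3,4a,8,8-tetramethyl-4a,5,6,7,8,8a-hexahydronaphthalen-2(1H)-one | CC1=C(CC[C@]2(CCO)COC(C)(C)O2)[C@]2(C)CCCC(C)(C)[C@H]2[C@@H](O)C1=O | intermediate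
31 | {(4S)-2,2-dimethyl-4-[2-(ring system of 30)ethyl]-1,3-dioxolan-4-yl}acetic acid | CC1=C(CC[C@]2(CC(=O)O)COC(C)(C)O2)[C@]2(C)CCCC(C)(C)[C@H]2[C@@H](O)C1=O | intermediate (not isolated)
32 | (3S)-3-hydroxy-3-(hydroxymethyl)-5-(ring system of 30)pentanoic acid | CC1=C(CC[C@@](O)(CO)CC(=O)O)[C@]2(C)CCCC(C)(C)[C@H]2[C@@H](O)C1=O | intermediate (not isolated)
33 | (1R,4aR,8aR)-1-hydroxy-4-{2-[(3S)-3-hydroxy-5-oxooxolan-3-yl]ethyl}-3,4a,8,8-tetramethyl-4a,5,6,7,8,8a-hexahydronaphthalen-2(1H)-one (CNP0324736.4) | CC1=C(CC[C@@]2(O)COC(=O)C2)[C@]2(C)CCCC(C)(C)[C@H]2[C@@H](O)C1=O | target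

## Step count and least certain steps

Total: 19 steps. Longest linear sequence: 17 steps (7 to 33, steps 3–19); the dienone branch (steps 1–2) joins at step 11.

Step 11 (key step). The most likely failure is weak discrimination between the two enone arms. The ligand fixes the enantioface of the C=C that is attacked, but which arm offers that face depends on whether the reagent passes the methyl group or the first CH2 of the chain at C10, and these two substituents are of similar local size. Every attack on the chain side ends, after step 12, as the C10 epimer of 20, which differs only in the relation of two remote centres and would be hard to remove. Competing 1,2-addition and slow C-methylation of the magnesium enolate are lesser concerns.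
Fallback: the arm selection is separated from the fragment coupling. Setting out from 6, an ene-reductase of the Old Yellow Enzyme family (NADPH recycled with glucose and glucose dehydrogenase) reduces one enantiotopic C=C; a binding pocket, not a torsional contact, tells the methyl group from the lipophilic chain. This gives (R)-4-methyl-4-(4-methylpent-3-en-1-yl)cyclohex-2-en-1-one F1. Achiral CuBr·SMe2-catalysed addition of 17 to the remaining enone arm of F1 and methylation of the enolate with CH3I/DMPU give the saturated ketone F2, in which C8 and C9 are again of no consequence. Twofold dehydrogenation with IBX (C8–C9 and C5–C6) returns to the route at 20.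

Step 12. The dehydrogenation must create a tetrasubstituted alkene between two congested carbons. Enolisation toward the tertiary C8–H and the subsequent oxidation may be slow, and prolonged heating with IBX invites oxidation elsewhere.
Fallback: a selenoxide elimination replaces the direct dehydrogenation. Setting out from 19, LiN(iPr)2 (THF, −78 °C) and PhSeBr give the α-phenylselanyl ketone F3, with selenium entering anti to the C9 chain and therefore syn to H9. Oxidation with H2O2/pyridine (CH2Cl2, 0 °C) and syn-elimination toward C9 return to the route at 20; any exocyclic isomer would be brought into conjugation with RhCl3·3H2O.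

Step 13. The tertiary radical must attack a β-carbon next to the quaternary C10. Before it does so it may be quenched by a second hydrogen transfer (simple alkene reduction), or the cross-conjugated dienone may itself be reduced by the metal hydride.
Fallback: ring A is closed before the second unsaturation is introduced, so that only one acceptor is present. Setting out from 19, the same iron hydride conditions give the cis-fused saturated decalone F4. Its thermodynamic trimethylsilyl enol ether F5 (Me3SiCl, NaI, Et3N, MeCN) is dehydrogenated with Pd(OAc)2 (Saegusa–Ito oxidation, divalent palladium), and the route is rejoined at 21.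

Step 16. Three events are asked of one flask. Loss of control can arise from protonation of the enol at C5 on the wrong face, from shift of the α-ketol 27 to the conjugated 6-hydroxy-7-ketone before hydride reaches C6 (which would set C6 by protonation and favour the equatorial alcohol), or from stalling of the first reduction on the chelated diosphenol.
Fallback: the sequence is taken apart with the enol masked. Setting out from 25, Et3SiCl/imidazole gives the triethylsilyl enol ether F6. DIBAL-H (CH2Cl2, −78 °C) reduces C7 to the alcohol F7. Buffered hydrolysis of the silyl enol ether (PPTS, MeOH) releases 27 under equilibrating conditions as an isolated compound, and its separate reduction with NaBH4 (MeOH, −20 °C) returns to the route at 28.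

## Further compounds

F1 | step 11 | (R)-4-methyl-4-(4-methylpent-3-en-1-yl)cyclohex-2-en-1-one | O=C1C=C[C@](C)(CCC=C(C)C)CC1
F2 | step 11 | (4R)-3-SC-2,4-dimethyl-4-(4-methylpent-3-en-1-yl)cyclohexan-1-one (C2 and C3 unassigned) | CC1C(=O)CC[C@@](C)(CCC=C(C)C)C1CC[C@]1(CCO[Si](C)(C)C(C)(C)C)COC(C)(C)O1
F3 | step 12 | 6-(phenylselanyl) derivative of 19 (selenium on C8, anti to the C9 chain) | C[C@]1([Se]c2ccccc2)C(=O)C=C[C@@](C)(CCC=C(C)C)[C@@H]1CC[C@]1(CCO[Si](C)(C)C(C)(C)C)COC(C)(C)O1
F4 | step 13 | cis-fused 4-SC-3,4a,8,8-tetramethyloctahydronaphthalen-2(1H)-one (C8 and C9 as in 19) | C[C@H]1C(=O)C[C@H]2C(C)(C)CCC[C@@]2(C)[C@@H]1CC[C@]1(CCO[Si](C)(C)C(C)(C)C)COC(C)(C)O1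
F5 | step 13 | trimethylsilyl enol ether of F4 (C7=C8) | CC1=C(O[Si](C)(C)C)C[C@H]2C(C)(C)CCC[C@@]2(C)[C@@H]1CC[C@]1(CCO[Si](C)(C)C(C)(C)C)COC(C)(C)O1
F6 | step 16 | triethylsilyl enol ether of diosphenol 25 | CC1=C(CC[C@]2(CCO[Si](C)(C)C(C)(C)C)COC(C)(C)O2)[C@]2(C)CCCC(C)(C)C2=C(O[Si](CC)(CC)CC)C1=O
F7 | step 16 | C7 alcohol from reduction of F6 (C7 epimers) | CC1=C(CC[C@]2(CCO[Si](C)(C)C(C)(C)C)COC(C)(C)O2)[C@]2(C)CCCC(C)(C)C2=C(O[Si](CC)(CC)CC)C1O
A1 | alternative 1 | 2-methoxy-3,5-dimethylcyclohexa-2,5-diene-1,4-dione | COC1=C(C)C(=O)C(C)=CC1=O
A2 | alternative 1 | 4-methylpenta-1,3-diene | C=CC=C(C)C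
A3 | alternative 1 | cis-fused 3-methoxy-2,5,5,8a-tetramethyl-4a,5,8,8a-tetrahydronaphthalene-1,4-dione | CC1=C(OC)C(=O)[C@H]2C(C)(C)C=CC[C@@]2(C)C1=O
A4 | alternative 2 | 3-(tert-butyldimethylsilyloxy)-3-[2-(6-O-silylated ring system of 33)ethyl]cyclobutan-1-one | CC1=C(CCC2(O[Si](C)(C)C(C)(C)C)CC(=O)C2)[C@]2(C)CCCC(C)(C)[C@H]2[C@@H](O[Si](C)(C)C(C)(C)C)C1=O
A5 | alternative 2 | bis(tert-butyldimethylsilyl) ether of 33 | CC1=C(CC[C@@]2(O[Si](C)(C)C(C)(C)C)COC(=O)C2)[C@]2(C)CCCC(C)(C)[C@H]2[C@@H](O[Si](C)(C)C(C)(C)C)C1=O
A6 | alternative 3 | (Z)-vinyl iodide carrying SC on C9 and the 2,6,6-trimethylcyclohex-2-enyl ring on C5 (C6, C7 unassigned) | C/C(=C(/I)CC[C@]1(CCO[Si](C)(C)C(C)(C)C)COC(C)(C)O1)C(O)C(O[Si](C)(C)C(C)(C)C)[C@@H]1C(C)=CCCC1(C)C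
A7 | alternative 3 | cis-fused decalin 1,8-diene with 6-silyloxy and 7-hydroxy groups (C6, C7 unassigned) | CC1=C(CC[C@]2(CCO[Si](C)(C)C(C)(C)C)COC(C)(C)O2)[C@]2(C)C=CCC(C)(C)[C@@H]2C(O[Si](C)(C)C(C)(C)C)C1O
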